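The constants used here stand for no real mixture; the rest is arithmetic.

The pitfall here is to reckon the target from its making step and treat the side step as a small tax, when the side step feeds on the same starting material.

starting material 0.20 M; reagent in the second phase 2.50 equiv; time 10 d; volume of the second phase over the first 0.50

    target → decomposed product (k1 = 0.013 /h)
    target ⇌ product in the second phase, rate k2*([target] - [product in the second phase]/K2) per volume of the first phase (K2 = 19, k2 = 0.026 /h)
    starting material + target ⇌ idle adduct, settled at all times (K3 = 13 /M)
    starting material + reagent in the reaction phase → target (k4 = 0.077 /M/h)
    starting material + target → side product (k5 = 1.1 /M/h)
    reagent in the reaction phase ⇌ reagent in the second phase, rate k6*([reagent in the reaction phase] - [reagent in the second phase]/K6) per volume of the first phase (K6 = 1.3, k6 = 0.0076 /h)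

1. the target and product in the second phase and idle adduct together standing at 10 d, as a percentage of the starting material charged
2. part of the starting material charged that has reacted at 10 d

- percent here means starting material units held: one idle adduct or side product counts as two
- what is said of target includes product in the second phase and idle adduct
- in the second phase: reagent in the second phase, product in the second phase; everything else is in the first
- charges count per volume of the first phase; a concentration in a rate is the amount of a species over the volume of its own phase; every rate counts per litre of the first phase
- in an amount of target, one idle adduct counts as one target
- run time (flask): 10 d

I build the flask up one process at a time, and I start with the making step. Reagent leaks out of the second phase with a time of 2.16 d. It moves toward a balance of 0.242 M in the reaction phase, a figure that already pays one reagent for every two starting material units. After one leak time, c(reagent in the reaction phase) is 0.153 M. At that level the making step by itself turns 94.1% of the charge into target by 10 d.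

Now I add the side step. Its rate and the making rate both carry c(starting material), so that factor cancels, and free target stops rising where the two rates are equal. That gives c(target) = c(reagent in the reaction phase)/S, with the selectivity factor S = 14.3. Here this is 0.0107 M, or 5.36% of the charge. I call it the target ceiling, the free target level at which the side step removes what the making step delivers. The number drops from 94.1% to that. At the ceiling, starting material also goes twice as fast.

The rest is a correction. As charged, the side step gives free target a half-life of 0.13 d, shorter than the 2.2 d of decomposition. So I divide the ceiling by 1 + 0.0355 M/c(starting material). I let reagent arrive one leak time late and then stand at its balance, and I let starting material go twice as fast as by the making step, so my estimate for reaching that level is about 4.09 d. With free target held at the full ceiling, I put what the second phase collects until then at 13.7% of the charge, and the free target I reckon for that moment adds 2.68%. I drop the idle adduct. My reckoning is y = 16.4%, and with reagent at balance afterwards, cv = 98.7%.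

The forecast says 15% and 99%, holding that “the side reaction consumes most of the target”. Its y is below mine.

The simulation gives 15.2% and 98.9%. The conversion of starting material + target into side product is the main reason for the low y: y is 15.2% with that step and 58.1% with it struck out. The ceiling bounds free target, not what has escaped, so product in the second phase reaches 13.5% at 10.0 d, above the ceiling's 5.36%. In the same flask read at 2.5 d, the readings of 0.154 M reagent and 45.7% starting material put the corrected ceiling at 3.88%, and free target, with one idle adduct counted as one target, stands at 4.04%.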